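- I followed the reagent. On the list of suspects one step consumes reagent and each turn gives one target, and less reagent than starting material is charged. So reagent is the limiting reagent, and I carried the ceiling, charged [reagent] over charged [starting material], 70.0%: target is the ceiling times the fraction of reagent used.

| flask | starting material | reagent | transfer agent | initiator | remark | time |
|---|---|---|---|---|---|---|
| Wednesday's | 0.042 M (fed, over 1.5 h) | 0.0294 M | 0.042 M | 2.8 mM | run made earlier |  |
| violet | 0.042 M | 0.0294 M | 0.150 M | 4.2 mM | everything together at the start | 1.5 h |
| amber | 0.042 M (fed, over 1.5 h) | 0.0294 M | 0.0420 M | 4.2 mM |  | 1.5 h |

Wednesday's run (percent of the starting material charged)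

| time / min | target / % | starting material / % |
|---|---|---|
| 3.00 | 0 | 1.9 |
| 8.00 | 3.9 | 5.0 |
| 15.0 | 6.9 | 9.3 |
| 25.0 | 12.5 | 14.3 |
| 30.0 | 16.9 | 16.2 |

(readings scatter by 0.5 percentage points)

- a species is counted by the starting material in it: one homo dimer counts as two
- on the list of suspects stand: initiator -> 2 initiating radical; starting material + initiating radical -> capped initiator + first chain carrier; reagent + first chain carrier -> target + second chain carrier; starting material + second chain carrier -> released group + first chain carrier; transfer agent + first chain carrier -> side product + idle radical; 2 idle radical -> ended radicals; 2 second chain carrier -> ended chains; 2 starting material -> homo dimer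
- percentages count the whole charge, also what has not yet gone in
- no earlier run changes the charge of initiator; that part of a forecast is a guess
- no earlier run changes the charge of transfer agent; that part of a forecast is a guess

- which of the two ends with the higher amount of target, in percent of the starting material charged ("neither" if they lie within 2 percentage points) (violet / amber / neither)
- target at the end, in percent of the starting material charged, violet
- target at the end, in percent of the starting material charged, amber

- I worked with the fraction left, one minus target over ceiling. By the readings, Wednesday's flask kept 90.1% of its reagent at 15.0 min and 75.9% at 30.0 min. So its pseudo-first-order constant of reagent loss read 0.00692 min⁻¹ over the first stretch and 0.0115 min⁻¹ over the second.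
- That constant in Wednesday's flask rose 1.66-fold, and I set this against the starting material read inside the two stretches, 5.0% at 8.00 min and 14.3% at 25.0 min, an exponent reading 0.483, rough at this scatter. I took a square root, and the same root for [initiator], which is a guess.
- Wednesday's flask held about half of what had been fed at 30.0 min, so as an estimate I let amber climb steadily to that share of its charge by the end of the feed, a mean starting material of 24.3%. That makes amber's constant 0.0184 min⁻¹, with 19.2% of its reagent left and 56.6% target.
- Violet starts at the full charge, which gives 0.0373 min⁻¹ and 67.6% target, with [transfer agent] left unscaled, again a guess.
- The weak link was holding violet's starting material at the full charge. Letting it slide to what the ceiling spares, 30.0%, and averaging the root gave 0.0288 min⁻¹ and 64.8% target, so I stood on violet.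
- The forecast differed from my reckoning: amber, with 35% for violet and 55% for amber, since in violet “the chain shortens”.
- The flasks gave 67.4% for violet and 59.1% for amber, so violet ended higher.

    initiator → 2 initiating radical (k = 0.0210 min⁻¹)
    starting material + initiating radical → capped initiator + first chain carrier (k = 1.90 × 10⁵ M⁻¹ s⁻¹)
    reagent + first chain carrier → target + second chain carrier (k = 22000 M⁻¹ s⁻¹)
    starting material + second chain carrier → released group + first chain carrier (k = 2.80 × 10⁵ M⁻¹ min⁻¹)
    transfer agent + first chain carrier → side product + idle radical (kL = 14000 M⁻¹ min⁻¹)
    2 idle radical → ended radicals (k = 2.00 × 10⁶ M⁻¹ s⁻¹)
    2 second chain carrier → ended chains (k = 3.90 × 10⁷ M⁻¹ s⁻¹)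
    2 starting material → homo dimer (k = 0.100 M⁻¹ min⁻¹)

- The ceiling times the reagent used gives 67.4% for violet and 58.8% for amber. In amber, the half-life of reagent by its own step was 0.63 h at 0.736 h, shorter than the 1.5 h run, and 16% of its reagent stood at the end. The neighbour of amber charged with 0.012 M of reagent has a ceiling of 28.6%; it ended at 28.5% target, with 0.0960% of its reagent left.

The numbers in the tables are simulated for substances that don't exist; the scatter is artificial.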